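**Plan**
- The retrosynthesis first cuts the bond between C6 of ring A and the CH2 bridge, giving a ring A vinylogous acid and a ring B Mannich base that serves as an ortho-quinone methide precursor.
- C4 of ring A is stereogenic only because C2 carries hexanoyl and C6 the bridge. With hexanoyl on both C2 and C6, a mirror plane runs through C4 and C1=O and the two acyl groups are enantiotopic. The chiral monoacyl ring is therefore traced back to this achiral diacyl dienone.
- The diacyl dienone is cut at the C4–prenyl bond and at both ring–acyl bonds, back to 2,4,6-trihydroxytoluene. Ring B is cut at CH2–N, O–CH3 and ring–butanoyl, back to phloroglucinol.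
- Forward: no ring is built, since both carbocycles come from phloroglucinols. Ring A is acylated twice, dearomatised by prenylation and mono-deacylated, ring B is made in three steps, and the methylene bridge joins the halves last.
- The single stereocentre (4R) comes from a C–C hydrolase that removes one of the two enantiotopic hexanoyl groups; nothing afterwards touches C4.

Key step: step 3

Assumption: ring A is written throughout as the 3,5-dihydroxy-2,5-dien-1-one tautomer of the target SMILES, in which the quaternary carbon of 6 and 13 is 4R by CIP analysis. A hydrolase variant of this sense is taken to be obtainable by screening and directed evolution, using the enantiocomplementary lineage if the first hits prefer the other acyl group.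

**Step 1**
Reactants: 1 2,4,6-trihydroxytoluene; 2 hexanoyl chloride
Product: 3 1,1'-(2,4,6-trihydroxy-5-methyl-1,3-phenylene)di(hexan-1-one)
Conditions: 2 (2.3 equiv), AlCl3 (4.5 equiv), PhNO2/CH2Cl2, 0 → 70 °C; then ice/aq. HCl
Reagents that add atoms: none
Why: Twofold Friedel–Crafts C-acylation (any aryl ester formed first undergoes Fries rearrangement under the same conditions) fills the only two free positions of the electron-rich methylphloroglucinol, so the substrate fixes the regiochemistry.

**Step 2**
Reactants: 3 1,1'-(2,4,6-trihydroxy-5-methyl-1,3-phenylene)di(hexan-1-one); 4 1-bromo-3-methylbut-2-ene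
Product: 5 2,6-dihexanoyl-3,5-dihydroxy-4-methyl-4-(3-methylbut-2-enyl)cyclohexa-2,5-dien-1-one (achiral)
Conditions: NaOMe (3 equiv), MeOH, 0 °C; 4 (1.3 equiv), 0 °C → rt; then aq. HCl
Reagents that add atoms: none
Why: Base-mediated dearomative C-alkylation of a diacylphloroglucinol, as in the classical preparation of diacylfilicinic acids, where the methyl-bearing carbon is the only ring carbon of the polyanion free to take the prenyl group; both flanking carbons carry hexanoyl, so the new quaternary carbon lies on a mirror plane and is not stereogenic.

**Step 3**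
Reactants: 5 2,6-dihexanoyl-3,5-dihydroxy-4-methyl-4-(3-methylbut-2-enyl)cyclohexa-2,5-dien-1-one
Product: 6 (4R)-2-hexanoyl-3,5-dihydroxy-4-methyl-4-(3-methylbut-2-enyl)cyclohexa-2,5-dien-1-one
Conditions: evolved diacylphloroglucinol-type C–C hydrolase (zinc-dependent; ZnSO4 10 µM), HEPES buffer pH 7.5, 10% DMSO, 30 °C; then pH 2, EtOAc extraction
Reagents that add atoms: none
Why: Proposed new method: an enzyme-activated water adds to one hexanoyl C=O of the bound substrate anion, and the tetrahedral adduct collapses by retro-Claisen cleavage of the exocyclic C–C bond, expelling ring A as a delocalised tricarbonyl enolate that is protonated at C6 while hexanoic acid leaves. The closest known reaction types are the hydrolytic removal of exactly one acyl group from 2,4-diacetylphloroglucinol and from phloretin by C–C hydrolases, the retro-Claisen desymmetrisation of prochiral bicyclic β-diketones by 6-oxocamphor hydrolase, and the esterase desymmetrisation of prochiral diesters; what is new is cleavage of a C-acyl group from a dearomatised ring with a quaternary carbon. No ring closes and no skeletal bond forms. C4 becomes stereogenic under control of the protein: the pocket must seat the methyl and the prenyl group on C4 in different sub-sites, so only one of the two mirror-related hexanoyl carbonyls, the one whose loss leaves the 4R compound, reaches the activated water. The step needs selectivity between enantiotopic groups and a stop after one cleavage; the first rests on the methyl/prenyl recognition, the second on the loss of the two-acyl binding mode in 6, as with the natural enzymes that leave the monoacyl product untouched, and the triketone anion should not hydrolyse in neutral buffer without enzyme, which would otherwise give racemic product. Variants are to be found by screening hydrolase homologues and improved by saturation mutagenesis at the acyl channel and the C4 pocket, with the enantiomeric purity of 6 read out by chiral HPLC.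

**Step 4**
Reactants: 7 phloroglucinol; 8 butanoyl chloride
Product: 9 1-(2,4,6-trihydroxyphenyl)butan-1-one
Conditions: 8 (1.05 equiv), AlCl3 (3.5 equiv), PhNO2/CH2Cl2, 0 °C → rt; then ice/aq. HCl
Reagents that add atoms: none
Why: Friedel–Crafts mono-acylation of phloroglucinol; the first acyl group deactivates the ring, so one equivalent of acid chloride should stop at the monoketone.

**Step 5**
Reactants: 9 1-(2,4,6-trihydroxyphenyl)butan-1-one
Product: 10 1-(2,6-dihydroxy-4-methoxyphenyl)butan-1-one
Conditions: Me2SO4 (1.0 equiv), K2CO3 (1.0 equiv), acetone, rt → 50 °C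
Reagents that add atoms: dimethyl sulfate, COS(=O)(=O)OC
Why: Selective Williamson O-methylation; the 4-hydroxyl para to the ketone is the most acidic and is not hydrogen-bonded to the carbonyl, so one equivalent of base and methylating agent should react there ahead of the two chelated ortho hydroxyls.

**Step 6**
Reactants: 10 1-(2,6-dihydroxy-4-methoxyphenyl)butan-1-one
Product: 11 1-[3-[(dimethylamino)methyl]-2,6-dihydroxy-4-methoxyphenyl]butan-1-one
Conditions: CH2(NMe2)2 (1.05 equiv), EtOH, 0 °C → rt
Reagents that add atoms: N,N,N',N'-tetramethylmethanediamine, CN(C)CN(C)C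
Why: Mannich aminomethylation with a preformed aminal; the acidic phenol protonates the aminal to release the iminium ion, which attacks one of the two equivalent free ring positions, and the zwitterionic mono-Mannich base is deactivated towards a second substitution.

**Step 7**
Reactants: 6 (4R)-2-hexanoyl-3,5-dihydroxy-4-methyl-4-(3-methylbut-2-enyl)cyclohexa-2,5-dien-1-one; 11 1-[3-[(dimethylamino)methyl]-2,6-dihydroxy-4-methoxyphenyl]butan-1-one
Product: 13 (4R)-6-[(3-butanoyl-2,4-dihydroxy-6-methoxyphenyl)methyl]-2-hexanoyl-3,5-dihydroxy-4-methyl-4-(3-methylbut-2-enyl)cyclohexa-2,5-dien-1-one (CNP0219674.1), via ring B ortho-quinone methide 12 (not isolated)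
Conditions: 6 (1.2 equiv), slow addition of 11, 1,4-dioxane, 80 °C, N2; then dilute aq. HCl work-up
Reagents that add atoms: none
Why: The acidic partner 6 protonates the amine of 11, thermal retro-Mannich loss of dimethylamine gives the ortho-quinone methide, and C6 of 6, its only free nucleophilic carbon, adds in a Michael reaction that re-aromatises ring B; C4 is quaternary, takes no part and keeps its configuration.

**Compound list**
1 | 2,4,6-trihydroxytoluene | Cc1c(O)cc(O)cc1O | starting material
2 | hexanoyl chloride | CCCCCC(Cl)=O | starting material
3 | 1,1'-(2,4,6-trihydroxy-5-methyl-1,3-phenylene)di(hexan-1-one) | Cc1c(O)c(C(=O)CCCCC)c(O)c(C(=O)CCCCC)c1O | intermediate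
4 | 1-bromo-3-methylbut-2-ene | CC(C)=CCBr | starting material
5 | 2,6-dihexanoyl-3,5-dihydroxy-4-methyl-4-(3-methylbut-2-enyl)cyclohexa-2,5-dien-1-one (achiral) | CCCCCC(=O)C1=C(O)C(C)(CC=C(C)C)C(O)=C(C(=O)CCCCC)C1=O | intermediate
6 | (4R)-2-hexanoyl-3,5-dihydroxy-4-methyl-4-(3-methylbut-2-enyl)cyclohexa-2,5-dien-1-one | CCCCCC(=O)C1=C(O)[C@](C)(CC=C(C)C)C(O)=CC1=O | intermediate
7 | phloroglucinol | Oc1cc(O)cc(O)c1 | starting material
8 | butanoyl chloride | CCCC(Cl)=O | starting material
9 | 1-(2,4,6-trihydroxyphenyl)butan-1-one | CCCC(=O)c1c(O)cc(O)cc1O | intermediate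
10 | 1-(2,6-dihydroxy-4-methoxyphenyl)butan-1-one | CCCC(=O)c1c(O)cc(OC)cc1O | intermediate
11 | 1-[3-[(dimethylamino)methyl]-2,6-dihydroxy-4-methoxyphenyl]butan-1-one | CCCC(=O)c1c(O)cc(OC)c(CN(C)C)c1O | intermediate
12 | 2-butanoyl-3-hydroxy-5-methoxy-6-methylidenecyclohexa-2,4-dien-1-one (ring B ortho-quinone methide) | CCCC(=O)C1=C(O)C=C(OC)C(=C)C1=O | intermediate
13 | (4R)-6-[(3-butanoyl-2,4-dihydroxy-6-methoxyphenyl)methyl]-2-hexanoyl-3,5-dihydroxy-4-methyl-4-(3-methylbut-2-enyl)cyclohexa-2,5-dien-1-one | CCCCCC(=O)C1=C(O)[C@](C)(CC=C(C)C)C(O)=C(Cc2c(OC)cc(O)c(C(=O)CCC)c2O)C1=O | target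

**Count**
Total steps: 7. Longest linear sequence: 4 steps (steps 1, 2, 3, 7 or steps 4, 5, 6, 7).

**Steps most likely to fail**

Step 3. The hydrolase may not turn over a dearomatised, quaternary-substituted substrate at a useful rate, may discriminate poorly between the two enantiotopic acyl groups, or may go on to cleave the second acyl group. The fallback uses known chemistry, sets out from 1 and returns at 6. Friedel–Crafts acylation of 1 with one equivalent of 2 (AlCl3, PhNO2/CH2Cl2) gives 1-(2,4,6-trihydroxy-3-methylphenyl)hexan-1-one F1. Prenylation of F1 with 4 and NaOMe in MeOH, in the manner of the classical acylfilicinic acid synthesis, dearomatises at the methyl-bearing carbon to give racemic 2-hexanoyl-3,5-dihydroxy-4-methyl-4-(3-methylbut-2-enyl)cyclohexa-2,5-dien-1-one F2; it must be separated from material prenylated at the free aromatic position. Preparative chromatography on a chiral stationary phase then delivers 6 and sets aside (4S)-2-hexanoyl-3,5-dihydroxy-4-methyl-4-(3-methylbut-2-enyl)cyclohexa-2,5-dien-1-one F3.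

Step 2. Alkylation at oxygen instead of the methyl-bearing carbon, and solvolysis of the allylic bromide by methoxide, may consume the material. The fallback sets out from 3 and returns at 5, replacing the SN2 alkylation by a catalytic allylic substitution followed by olefin metathesis. Decarboxylative Tsuji–Trost allylation of 3 with allyl methyl carbonate and Pd(PPh3)4 (zerovalent palladium) in THF should give 2,6-dihexanoyl-3,5-dihydroxy-4-methyl-4-(prop-2-enyl)cyclohexa-2,5-dien-1-one F4, since O-allyl products re-ionise on palladium and funnel to the C-allyl dienone. Cross-metathesis of F4 with 2-methylbut-2-ene using second-generation Grubbs catalyst in CH2Cl2 at 40 °C then converts allyl into prenyl and gives 5.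

Step 7. The quinone methide may be captured by a second molecule of 11 or by the free ring B position of the product (oligomerisation), and methylene exchange between the rings may scramble the bridge. The fallback reverses the roles of the two halves, sets out from 6 and 10 and returns at 13. Aminomethylation of 6 with CH2(NMe2)2 gives (4R)-6-[(dimethylamino)methyl]-2-hexanoyl-3,5-dihydroxy-4-methyl-4-(3-methylbut-2-enyl)cyclohexa-2,5-dien-1-one F5. On gentle warming F5 loses dimethylamine to (4S)-2-hexanoyl-3-hydroxy-4-methyl-4-(3-methylbut-2-enyl)-6-methylidenecyclohex-2-ene-1,5-dione F6, which is not isolated; it has the same spatial arrangement at C4 as 6, and the descriptor changes only through the CIP order. An excess of 10, recoverable and symmetric, adds through one of its two equivalent free ring carbons to give 13, as in the Knoevenagel–Michael couplings used for related acylphloroglucinol dimers.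

**Further compounds**
F1 | step 3 | 1-(2,4,6-trihydroxy-3-methylphenyl)hexan-1-one | CCCCCC(=O)c1c(O)cc(O)c(C)c1O
F2 | step 3 | racemic 2-hexanoyl-3,5-dihydroxy-4-methyl-4-(3-methylbut-2-enyl)cyclohexa-2,5-dien-1-one | CCCCCC(=O)C1=C(O)C(C)(CC=C(C)C)C(O)=CC1=O
F3 | step 3 | (4S)-2-hexanoyl-3,5-dihydroxy-4-methyl-4-(3-methylbut-2-enyl)cyclohexa-2,5-dien-1-one | CCCCCC(=O)C1=C(O)[C@@](C)(CC=C(C)C)C(O)=CC1=O
F4 | step 2 | 2,6-dihexanoyl-3,5-dihydroxy-4-methyl-4-(prop-2-enyl)cyclohexa-2,5-dien-1-one | CCCCCC(=O)C1=C(O)C(C)(CC=C)C(O)=C(C(=O)CCCCC)C1=O
F5 | step 7 | (4R)-6-[(dimethylamino)methyl]-2-hexanoyl-3,5-dihydroxy-4-methyl-4-(3-methylbut-2-enyl)cyclohexa-2,5-dien-1-one | CCCCCC(=O)C1=C(O)[C@](C)(CC=C(C)C)C(O)=C(CN(C)C)C1=O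
F6 | step 7 | (4S)-2-hexanoyl-3-hydroxy-4-methyl-4-(3-methylbut-2-enyl)-6-methylidenecyclohex-2-ene-1,5-dione | CCCCCC(=O)C1=C(O)[C@](C)(CC=C(C)C)C(=O)C(=C)C1=O
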